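Early in the closed runs with equal D and J, the X readings climb to a peak, and the height of that peak sinks as more E is charged.

| flask | D | J | E | remark | time |
|---|---|---|---|---|---|
| blue | 0.20 M | 0.20 M | 4 mM | run made earlier |  |
| grey | 0.20 M | 0.20 M | 2 mM | run made earlier |  |
| violet | 0.20 M | 0.20 M | 3 mM | run made earlier |  |
| green | 0.20 M | 0.40 M | 4 mM | run made earlier |  |
| Friday's | 0.20 M | 0.200 M | 4.0 mM | a single well-mixed tank run continuously and read at steady state, 15 min in it on average |  |
| Tuesday's | 0.20 M | 0.200 M | 4.0 mM | a single well-mixed tank run continuously and read at steady state, 75.0 min in it on average |  |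
| Monday's | 0.20 M (fed, over 12.0 min) | 0.200 M | 4.0 mM | a stirred flask in which D is dosed at a steady rate over 12.0 min without added volume, worked up at 15 min | 15 min |
| Wednesday's | 0.20 M | 0.200 M | 4.0 mM | everything together in a closed stirred flask, run for 15 min | 15 min |

| run | time / min | X / % |
|---|---|---|
| blue | 0.667 | 34.2 |
| blue | 1.00 | 36.9 |
| blue | 1.50 | 38.1 |
| blue | 2.50 | 39.1 |
| blue | 4.00 | 37.9 |
| blue | 6.00 | 37.3 |
| blue | 10.0 | 37.2 |
| grey | 1.33 | 41.2 |
| grey | 2.00 | 42.7 |
| grey | 3.00 | 42.0 |
| grey | 5.00 | 42.2 |
| grey | 8.00 | 40.4 |
| grey | 12.0 | 38.0 |
| grey | 20.0 | 37.1 |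
| violet | 1.33 | 40.1 |
| violet | 2.00 | 40.8 |
| violet | 3.00 | 39.4 |
| violet | 5.00 | 39.9 |
| violet | 8.00 | 38.7 |
| violet | 12.0 | 37.8 |
| violet | 20.0 | 35.1 |
| green | 1.50 | 54.3 |
| green | 5.00 | 51.0 |
| green | 8.00 | 50.2 |
| green | 12.0 | 48.7 |
| green | 20.0 | 46.8 |

(each reading ± 0.5 percentage points)

- the stated concentrations are those of everything mixed, before any reaction; amounts are the same in each set-up
- steps that have been proposed: X + E <-> G + E; E -> Q; D + J <-> G; D + J <-> X
- the feed brings no volume worth counting
- the earlier runs were made in a closed, stirred flask

1. the set-up with the highest amount of X at the outlet or at the end, in percent of the D put in ("none" if the first two lie within 2 percentage points) (Friday's / Tuesday's / Monday's / Wednesday's / none)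
2. amount of X at the outlet or at the end, in percent of the D put in, Friday's
3. amount of X at the outlet or at the end, in percent of the D put in, Tuesday's
4. amount of X at the outlet or at the end, in percent of the D put in, Monday's
5. amount of X at the outlet or at the end, in percent of the D put in, Wednesday's

We build the flask up one process at a time, and this reckoning is ours. First we take the main step by itself, D + J ⇌ X. The peak readings at equal D and J are 42.7% in grey, 40.8% in violet and 39.1% in blue, nearly on a line in c_E. Drawing that line back to no E gives our reading of a ceiling for X at equal D and J: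

ceiling = 46.3%

D and J are charged equally and react one for one, so c_D = c_J. We call the quotient c_X/(c_D·c_J), read at this ceiling, the holding constant K_h, an equilibrium constant as read from the runs:

K_h = 8.03 M⁻¹

Next we add the drain of X to G by E. D and J refill part of what is drained, so X and D share whatever G has not taken, with c_X = K_h·c_D·c_J. Blue's last reading then implies G at 14.7% of the charge, while X stands 9.1 percentage points under the ceiling, which is less than the G made.

Then comes the rest. Blue is flat from 6.00 min to 10.0 min, which could mean a balance of X and G or a fading E. Violet's last reading, 35.1%, lies under that flat level, and we bet on fading E with a slow further route. On that bet the drain belongs to the first minutes, while Monday's D goes on arriving for 12.0 min. We therefore put Monday's near the ceiling.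

The forecast differs. It gave 38% for Friday's, 36% for Tuesday's, 38.5% for Monday's and 37% for Wednesday's, with best none. Of Monday's it said: “with older catalyst, so it may retain slightly more X”.

The flask gives 35.3% for Friday's, 32.0% for Tuesday's, 43.7% for Monday's and 35.5% for Wednesday's, so the best is Monday's.

    X + E ⇌ G + E, rate k1*[E]*[X] forward; the back reaction follows from the equilibrium constant (k = 3.20 M⁻¹ s⁻¹)
    E → Q (k = 0.0210 s⁻¹)
    D + J ⇌ G (K = 14.0 M⁻¹, k = 0.00290 M⁻¹ s⁻¹)
    D + J ⇌ X (K = 9.70 M⁻¹, k = 0.120 M⁻¹ s⁻¹)

E goes to Q with a half-life of 0.55 min, shorter than Monday's dosing time. Of the effects tried, E → Q is the largest single one on the gap between Monday's and Tuesday's: with that step struck out, the gap falls from 12 points to 0.075 points. Monday's ends with 9.10% of G, and K_h turns that into X of 40.6%, against 43.7% in the flask. Tuesday's tank holds 26.9% of G, and the same reckoning gives 29.9%, against 32.0% in the flask.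

(Readings and results were computed on assumed constants, and the scatter is random.)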